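The dihydrofuran ring is cut at O1–C7a and C3–C3a. In the target, the ring oxygen O1 and the carbinol carbon C3 sit on the adjacent benzene carbons C7a and C3a, so a C3a≡C7a aryne can take up both ends of an α-hydroxy aldehyde at once. Fluoride unmasks a chlorine-biased aryne from an ortho-silyl aryl triflate carrying the silyl-protected (R)-1-hydroxyethyl arm. The C2 hydroxyl of (R)-3-benzyloxy-2-hydroxy-3-methylbutanal adds at C7a and the aryl anion closes onto the aldehyde, giving the ring, both bonds and the C3 stereocentre in one operation. Dechlorination/debenzylation, double tigloylation, dehydration and allylic oxidation finish the synthesis.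

Key step: step 9

Assumption: atoms are numbered as in 1-benzofuran (O1, C2, C3, C3a, C4–C7, C7a), "tigloyl/tiglate" means (2E)-2-methylbut-2-enoyl/-enoate, and any minor enantiomer carried from step 2 or step 6 becomes a diastereomer at 18 that should be removable there.

Abbreviations: TBS = tert-butyldimethylsilyl, TMS = trimethylsilyl, Tf = trifluoromethanesulfonyl, Bn = benzyl.

Step 1
Reactants: 1 2'-chloro-4'-hydroxyacetophenone
Product: 2 4-acetyl-3-chlorophenyl N-(propan-2-yl)carbamate
Conditions: iPrNCO, Et3N (cat.), CH2Cl2, rt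
Reagents that add atoms: isopropyl isocyanate, CC(C)N=C=O
Why: Triethylamine-catalysed addition of the phenol O–H across the isocyanate (carbamoylation) gives the N-monoalkyl carbamate that later serves as ortho-directing group and as a base-cleavable handle for triflate installation.

Step 2
Reactants: 2 4-acetyl-3-chlorophenyl N-(propan-2-yl)carbamate
Product: 3 3-chloro-4-[(1R)-1-hydroxyethyl]phenyl N-(propan-2-yl)carbamate
Conditions: (S)-2-methyl-CBS-oxazaborolidine [(S)-1-methyl-3,3-diphenyltetrahydro-1H,3H-pyrrolo[1,2-c][1,3,2]oxazaborole] (10 mol%), BH3·SMe2, THF, −20 °C; MeOH quench, aqueous work-up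
Reagents that add atoms: none
Why: Corey–Bakshi–Shibata reduction: the oxazaborolidine–borane complex binds the ketone with the aryl group in the large-group position and delivers hydride to the Si face, setting the carbinol as (R), while the carbamate is inert to borane at this temperature.

Step 3
Reactants: 3 3-chloro-4-[(1R)-1-hydroxyethyl]phenyl N-(propan-2-yl)carbamate
Product: 4 4-[(1R)-1-(TBS-oxy)ethyl]-3-chlorophenyl N-(propan-2-yl)carbamate
Conditions: TBSCl, imidazole, DMF, rt
Reagents that add atoms: tert-butyldimethylsilyl chloride, CC(C)(C)[Si](C)(C)Cl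
Why: Imidazole-promoted silyl ether formation masks the secondary alcohol before the organolithium step and leaves the N–H carbamate untouched.

Step 4
Reactants: 4 4-[(1R)-1-(TBS-oxy)ethyl]-3-chlorophenyl N-(propan-2-yl)carbamate
Product: 8 4-[(1R)-1-(TBS-oxy)ethyl]-3-chloro-2-(trimethylsilyl)phenyl N-(propan-2-yl)carbamate, via N-silyl carbamate 5 (not isolated), via aryllithium 6 (not isolated), via C-silylated N-silyl carbamate 7 (not isolated)
Conditions: TBSOTf, TMEDA, Et2O, 0 °C → rt; n-BuLi, TMEDA, −78 °C; TMSCl, −78 °C → rt; aq. NaHSO4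
Reagents that add atoms: chlorotrimethylsilane, C[Si](C)(C)Cl
Why: Directed ortho-metalation: after transient N-silylation of the carbamate, n-BuLi/TMEDA removes the ring proton flanked by the carbamate oxygen and chlorine, which is by far the most acidic, the ortho-chloro aryllithium is held at −78 °C to prevent LiCl loss and anionic Fries shift, and C-silylation followed by acidic work-up (N–Si hydrolysis) gives the ortho-silyl carbamate.

Step 5
Reactants: 8 4-[(1R)-1-(TBS-oxy)ethyl]-3-chloro-2-(trimethylsilyl)phenyl N-(propan-2-yl)carbamate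
Product: 10 4-[(1R)-1-(TBS-oxy)ethyl]-3-chloro-2-(trimethylsilyl)phenyl trifluoromethanesulfonate, via silylphenol 9 (not isolated)
Conditions: DBU, Et2NH, MeCN, 40 °C; then PhNTf2, rt
Reagents that add atoms: N-phenylbis(trifluoromethanesulfonimide), O=S(=O)(N(c1ccccc1)S(=O)(=O)C(F)(F)F)C(F)(F)F
Why: Carbamate-to-triflate exchange: DBU triggers E1cB loss of isopropyl isocyanate from the N–H carbamate (trapped by Et2NH as a urea) and the phenoxide released is triflated in the same flask by PhNTf2, under conditions that leave the aryl–silicon bond and the silyl ether intact.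

Step 6
Reactants: 11 3-methylbut-2-en-1-ol (prenol)
Product: 12 [(2S)-3,3-dimethyloxiran-2-yl]methanol
Conditions: Ti(OiPr)4 (cat.), L-(+)-diethyl tartrate (cat.), t-BuOOH, 4 Å molecular sieves, CH2Cl2, −20 °C
Reagents that add atoms: tert-butyl hydroperoxide, CC(C)(C)OO
Why: Sharpless asymmetric epoxidation: the dimeric titanium tartrate complex binds the allylic alcohol and the peroxide and, with the L-(+)-tartrate, delivers oxygen to the enantioface that sets C2 as (S).

Step 7
Reactants: 12 [(2S)-3,3-dimethyloxiran-2-yl]methanol; 13 benzyl alcohol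
Product: 14 (2S)-3-(benzyloxy)-3-methylbutane-1,2-diol
Conditions: BnOH (excess), BF3·OEt2 (cat.), CH2Cl2, −20 → 0 °C
Reagents that add atoms: none
Why: Lewis acid-catalysed epoxide alcoholysis proceeds with SN1-like character at the tertiary carbon, so benzyl alcohol ends up on C3 while the C2–O bond and its (S) configuration are untouched.

Step 8
Reactants: 14 (2S)-3-(benzyloxy)-3-methylbutane-1,2-diol
Product: 15 (2R)-3-(benzyloxy)-2-hydroxy-3-methylbutanal
Conditions: TEMPO (2,2,6,6-tetramethylpiperidin-1-oxyl, cat.), PhI(OAc)2, CH2Cl2, rt; used crude at once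
Reagents that add atoms: none
Why: Oxoammonium oxidation (TEMPO/PhI(OAc)2) is selective for the primary over the hindered secondary hydroxyl and stops at the aldehyde in the absence of water, leaving C2 unchanged (its descriptor becomes R only because CHO now outranks the quaternary carbon).

Step 9
Reactants: 10 4-[(1R)-1-(TBS-oxy)ethyl]-3-chloro-2-(trimethylsilyl)phenyl trifluoromethanesulfonate; 15 (2R)-3-(benzyloxy)-2-hydroxy-3-methylbutanal
Product: 18 (2S,3S)-2-[2-(benzyloxy)propan-2-yl]-5-[(1R)-1-(TBS-oxy)ethyl]-4-chloro-2,3-dihydro-1-benzofuran-3-ol (2,3-trans), via chloroaryne 16 (not isolated), via aryl caesium adduct 17 (not isolated)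
Conditions: CsF (3 equiv), MeCN, 0 °C → rt; 10 added slowly to 15 (1.5 equiv)
Reagents that add atoms: none
Why: Proposed new method: CsF removes the trimethylsilyl group of 10 and triflate leaves, giving aryne 16; the fluoride-activated C2 hydroxyl of 15 adds to the aryne carbon remote from chlorine (future C7a), and the aryl anion 17 formed at C3a attacks the neighbouring aldehyde to make the C3a–C3 bond and, after proton transfer, the C3 carbinol. The closest known reaction type is the fluoride-induced aryne annulation in which a heteroatom adds to the aryne and the aryl anion closes onto a tethered carbonyl, as in the formation of indolin-3-ols from N-sulfonyl α-amino ketones and of xanthen-9-ols from salicylaldehydes; an aliphatic α-hydroxy aldehyde as partner is the untested element. The dihydrofuran ring closes in a 5-exo-trig mode (aryl anion onto C=O), as in Parham-type cyclisations of ortho-metalated aryl ethers. The new C3 stereocentre is controlled by the existing C2 stereocentre, because in the closing transition state the carbonyl oxygen should turn away from the bulky 2-(benzyloxy)propan-2-yl group, giving the 2,3-trans (2S,3S) alcohol, while C2 is carried unchanged from 15. The step needs regioselective O-addition and use of the secondary hydroxyl only: the inductive pull and aryne distortion caused by chlorine send oxygen to the distal carbon and stabilise the adjacent anion, the tertiary oxygen is capped as a non-migrating benzyl ether, and intramolecular carbonyl capture should outrun chloride loss or protonation of the anion.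

Step 10
Reactants: 18 (2S,3S)-2-[2-(benzyloxy)propan-2-yl]-5-[(1R)-1-(TBS-oxy)ethyl]-4-chloro-2,3-dihydro-1-benzofuran-3-ol
Product: 19 (2S,3S)-5-[(1R)-1-(TBS-oxy)ethyl]-2-(2-hydroxypropan-2-yl)-2,3-dihydro-1-benzofuran-3-ol
Conditions: H2 (1–4 atm), 10% palladium on carbon (Pd/C), NaOAc, EtOAc/MeOH, rt
Reagents that add atoms: none
Why: Heterogeneous catalytic hydrogenolysis cleaves the benzyl C–O bond and the aryl C–Cl bond in one operation, and an acetate buffer (chosen over an amine base, which would slow O-debenzylation on palladium) takes up HCl so that the benzylic C3–OH and the benzylic silyl ether are neither ionised nor hydrogenolysed.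

Step 11
Reactants: 19 (2S,3S)-5-[(1R)-1-(TBS-oxy)ethyl]-2-(2-hydroxypropan-2-yl)-2,3-dihydro-1-benzofuran-3-ol
Product: 20 (2S,3S)-5-[(1R)-1-hydroxyethyl]-2-(2-hydroxypropan-2-yl)-2,3-dihydro-1-benzofuran-3-ol
Conditions: Bu4NF, THF, 0 °C → rt
Reagents that add atoms: none
Why: Fluoride-mediated desilylation driven by Si–F bond formation frees the secondary benzylic alcohol without affecting any stereocentre.

Step 12
Reactants: 20 (2S,3S)-5-[(1R)-1-hydroxyethyl]-2-(2-hydroxypropan-2-yl)-2,3-dihydro-1-benzofuran-3-ol; 21 tigloyl chloride [(2E)-2-methylbut-2-enoyl chloride], two molecules per molecule of 20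
Product: 22 (1R)-1-[(2S,3S)-2-(2-hydroxypropan-2-yl)-3-(tigloyloxy)-2,3-dihydro-1-benzofuran-5-yl]ethyl tiglate
Conditions: 21 (2.5 equiv), pyridine, DMAP (4-(dimethylamino)pyridine, cat.), CH2Cl2, 0 °C → rt
Reagents that add atoms: tigloyl chloride (the second molecule of 21, which supplies the second ester group), C/C=C(\C)C(=O)Cl
Why: DMAP-catalysed acylation consumes two molecules of the acid chloride, one at each secondary hydroxyl, while the tertiary alcohol is too hindered to react; pyridine, unlike a trialkylamine, should not deprotonate the acylpyridinium at its γ-methyl (no vinylketene and no deconjugated ester), keeps the medium basic so that the electron-rich benzylic C–O bonds do not ionise, and the thermodynamically favoured (E)-geometry of the tigloyl group is retained.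

Step 13
Reactants: 22 (1R)-1-[(2S,3S)-2-(2-hydroxypropan-2-yl)-3-(tigloyloxy)-2,3-dihydro-1-benzofuran-5-yl]ethyl tiglate
Product: 23 (1R)-1-[(2R,3S)-2-(prop-1-en-2-yl)-3-(tigloyloxy)-2,3-dihydro-1-benzofuran-5-yl]ethyl tiglate
Conditions: Burgess reagent (methyl N-(triethylammoniosulfonyl)carbamate), toluene, 50 °C
Reagents that add atoms: none
Why: Burgess dehydration: the tertiary alkyl sulfamate undergoes thermal syn-elimination (Ei), and loss of a methyl hydrogen should be favoured statistically and electronically over loss of the oxygen-deactivated C2–H, giving the isopropenyl group under neutral conditions that spare the esters and both ring stereocentres.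

Step 14
Reactants: 23 (1R)-1-[(2R,3S)-2-(prop-1-en-2-yl)-3-(tigloyloxy)-2,3-dihydro-1-benzofuran-5-yl]ethyl tiglate
Product: 25 target CNP0292799.1 [(1R)-1-[(2R,3S)-2-(3-oxoprop-1-en-2-yl)-3-(tigloyloxy)-2,3-dihydro-1-benzofuran-5-yl]ethyl tiglate], via allylic alcohol 24 (not isolated)
Conditions: SeO2 (0.5 equiv), t-BuOOH, CH2Cl2, rt; then MnO2, CH2Cl2, rt
Reagents that add atoms: selenium dioxide, O=[Se]=O; tert-butyl hydroperoxide, CC(C)(C)OO
Why: Riley allylic oxidation (ene reaction of SeO2 followed by [2,3]-sigmatropic shift) should hydroxylate the methyl of the electron-rich 1,1-disubstituted alkene in preference to the C2 methine and the electron-poor tigloyl alkenes, and MnO2 then converts the allylic alcohol 24, together with any enal already present, into the enal under non-basic conditions that avoid β-elimination of the C3 ester.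

Compound list
1 | 2'-chloro-4'-hydroxyacetophenone [1-(2-chloro-4-hydroxyphenyl)ethan-1-one] | CC(=O)c1ccc(O)cc1Cl | starting material
2 | 4-acetyl-3-chlorophenyl N-(propan-2-yl)carbamate | CC(=O)c1ccc(OC(=O)NC(C)C)cc1Cl | intermediate
3 | 3-chloro-4-[(1R)-1-hydroxyethyl]phenyl N-(propan-2-yl)carbamate | C[C@@H](O)c1ccc(OC(=O)NC(C)C)cc1Cl | intermediate
4 | 4-[(1R)-1-(tert-butyldimethylsilyloxy)ethyl]-3-chlorophenyl N-(propan-2-yl)carbamate | C[C@@H](O[Si](C)(C)C(C)(C)C)c1ccc(OC(=O)NC(C)C)cc1Cl | intermediate
5 | 4-[(1R)-1-(tert-butyldimethylsilyloxy)ethyl]-3-chlorophenyl N-(tert-butyldimethylsilyl)-N-(propan-2-yl)carbamate (formed in the flask) | C[C@@H](O[Si](C)(C)C(C)(C)C)c1ccc(OC(=O)N(C(C)C)[Si](C)(C)C(C)(C)C)cc1Cl | intermediate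
6 | 2-lithio derivative of 5 (lithium on the ring carbon between the carbamate oxygen and chlorine; formed in the flask) | C[C@@H](O[Si](C)(C)C(C)(C)C)c1ccc(OC(=O)N(C(C)C)[Si](C)(C)C(C)(C)C)c([Li])c1Cl | intermediate
7 | 4-[(1R)-1-(tert-butyldimethylsilyloxy)ethyl]-3-chloro-2-(trimethylsilyl)phenyl N-(tert-butyldimethylsilyl)-N-(propan-2-yl)carbamate (formed in the flask) | C[C@@H](O[Si](C)(C)C(C)(C)C)c1ccc(OC(=O)N(C(C)C)[Si](C)(C)C(C)(C)C)c([Si](C)(C)C)c1Cl | intermediate
8 | 4-[(1R)-1-(tert-butyldimethylsilyloxy)ethyl]-3-chloro-2-(trimethylsilyl)phenyl N-(propan-2-yl)carbamate | C[C@@H](O[Si](C)(C)C(C)(C)C)c1ccc(OC(=O)NC(C)C)c([Si](C)(C)C)c1Cl | intermediate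
9 | 4-[(1R)-1-(tert-butyldimethylsilyloxy)ethyl]-3-chloro-2-(trimethylsilyl)phenol (formed in the flask) | C[C@@H](O[Si](C)(C)C(C)(C)C)c1ccc(O)c([Si](C)(C)C)c1Cl | intermediate
10 | 4-[(1R)-1-(tert-butyldimethylsilyloxy)ethyl]-3-chloro-2-(trimethylsilyl)phenyl trifluoromethanesulfonate | C[C@@H](O[Si](C)(C)C(C)(C)C)c1ccc(OS(=O)(=O)C(F)(F)F)c([Si](C)(C)C)c1Cl | intermediate
11 | 3-methylbut-2-en-1-ol (prenol) | CC(C)=CCO | starting material
12 | [(2S)-3,3-dimethyloxiran-2-yl]methanol | OC[C@@H]1OC1(C)C | intermediate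
13 | benzyl alcohol | OCc1ccccc1 | starting material
14 | (2S)-3-(benzyloxy)-3-methylbutane-1,2-diol | OC[C@H](O)C(C)(C)OCc1ccccc1 | intermediate
15 | (2R)-3-(benzyloxy)-2-hydroxy-3-methylbutanal | O=C[C@H](O)C(C)(C)OCc1ccccc1 | intermediate
16 | tert-butyl{(1R)-1-[2-chloro-3,4-didehydrophenyl]ethoxy}dimethylsilane (3-chloroaryne, formed in the flask) | C[C@@H](O[Si](C)(C)C(C)(C)C)C1=C(Cl)C#CC=C1 | intermediate
17 | (2R)-3-(benzyloxy)-2-{2-caesio-4-[(1R)-1-(tert-butyldimethylsilyloxy)ethyl]-3-chlorophenoxy}-3-methylbutanal (aryl caesium adduct, formed in the flask) | O=C[C@H](Oc1ccc([C@@H](C)O[Si](C)(C)C(C)(C)C)c(Cl)c1[Cs])C(C)(C)OCc1ccccc1 | intermediate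
18 | (2S,3S)-2-[2-(benzyloxy)propan-2-yl]-5-[(1R)-1-(tert-butyldimethylsilyloxy)ethyl]-4-chloro-2,3-dihydro-1-benzofuran-3-ol (2,3-trans) | CC(C)(OCc1ccccc1)[C@H]2Oc3ccc([C@@H](C)O[Si](C)(C)C(C)(C)C)c(Cl)c3[C@@H]2O | intermediate
19 | (2S,3S)-5-[(1R)-1-(tert-butyldimethylsilyloxy)ethyl]-2-(2-hydroxypropan-2-yl)-2,3-dihydro-1-benzofuran-3-ol | CC(C)(O)[C@H]1Oc2ccc([C@@H](C)O[Si](C)(C)C(C)(C)C)cc2[C@@H]1O | intermediate
20 | (2S,3S)-5-[(1R)-1-hydroxyethyl]-2-(2-hydroxypropan-2-yl)-2,3-dihydro-1-benzofuran-3-ol | CC(C)(O)[C@H]1Oc2ccc([C@@H](C)O)cc2[C@@H]1O | intermediate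
21 | tigloyl chloride [(2E)-2-methylbut-2-enoyl chloride] | C/C=C(\C)C(=O)Cl | starting material
22 | (1R)-1-[(2S,3S)-2-(2-hydroxypropan-2-yl)-3-{[(2E)-2-methylbut-2-enoyl]oxy}-2,3-dihydro-1-benzofuran-5-yl]ethyl (2E)-2-methylbut-2-enoate | CC(C)(O)[C@H]1Oc2ccc([C@@H](C)OC(=O)/C(C)=C/C)cc2[C@@H]1OC(=O)/C(C)=C/C | intermediate
23 | (1R)-1-[(2R,3S)-3-{[(2E)-2-methylbut-2-enoyl]oxy}-2-(prop-1-en-2-yl)-2,3-dihydro-1-benzofuran-5-yl]ethyl (2E)-2-methylbut-2-enoate | C=C(C)[C@H]1Oc2ccc([C@@H](C)OC(=O)/C(C)=C/C)cc2[C@@H]1OC(=O)/C(C)=C/C | intermediate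
24 | (1R)-1-[(2R,3S)-2-(3-hydroxyprop-1-en-2-yl)-3-{[(2E)-2-methylbut-2-enoyl]oxy}-2,3-dihydro-1-benzofuran-5-yl]ethyl (2E)-2-methylbut-2-enoate (formed in the flask) | C=C(CO)[C@H]1Oc2ccc([C@@H](C)OC(=O)/C(C)=C/C)cc2[C@@H]1OC(=O)/C(C)=C/C | intermediate
25 | CNP0292799.1, (1R)-1-[(2R,3S)-3-{[(2E)-2-methylbut-2-enoyl]oxy}-2-(3-oxoprop-1-en-2-yl)-2,3-dihydro-1-benzofuran-5-yl]ethyl (2E)-2-methylbut-2-enoate | C=C(C=O)[C@H]1Oc2ccc([C@@H](C)OC(=O)/C(C)=C/C)cc2[C@@H]1OC(=O)/C(C)=C/C | target

Total step count: 14 (arene branch steps 1–5, aldehyde branch steps 6–8, union in step 9, endgame steps 10–14).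
Longest linear sequence: 11 steps (steps 1–5 and 9–14).

Steps most likely to fail

Step 9 (proposed new method). The hindered secondary hydroxyl may add to the aryne too slowly, so that the aryne is consumed by the aldehyde carbonyl, by fluoride or by solvent-derived nucleophiles. The α-hydroxy aldehyde may epimerise or self-condense under basic fluoride before it is captured. The aryl anion may be protonated, or lose chloride, before it closes. Ring closure may also show poor facial selectivity. The fallback uses known reactions only, making C3a–C3 first by carbonyl addition and O1–C7a second by copper-catalysed arylation. It sets out from aldehyde 15 and rejoins the route at triol 20. Commercial 1-(4-bromo-3-iodophenyl)ethan-1-one F1 would be reduced as in step 2 to (1R)-1-(4-bromo-3-iodophenyl)ethan-1-ol F2 and silylated as in step 3 to [(1R)-1-(4-bromo-3-iodophenyl)ethoxy](tert-butyl)dimethylsilane F3. Aldehyde 15 would be O-silylated (TBSOTf, 2,6-lutidine, CH2Cl2, −78 °C) to (2R)-3-(benzyloxy)-2-(tert-butyldimethylsilyloxy)-3-methylbutanal F4. Iodine–magnesium exchange on F3 (iPrMgCl·LiCl, THF, −40 °C) would give the 2-bromoaryl Grignard reagent F5. Its addition to F4 under non-chelation (Felkin–Anh/Cornforth) control should give the 1,2-anti adduct F6, any syn epimer being separated. Bu4NF would remove both silyl groups to give triol F7. Ullmann-type intramolecular O-arylation (CuBr, 3,4,7,8-tetramethyl-1,10-phenanthroline, Cs2CO3, toluene, 100 °C), in which only the C2 hydroxyl can reach the bromide through a five-membered ring, would give dihydrobenzofuranol F8. Hydrogenolysis of the benzyl ether (H2, Pd/C, EtOAc) would then give 20.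

Step 14. The ene reaction at the 1,1-disubstituted alkene may be slow, so that oxidation at the γ-methyl groups of the tigloyl esters or ionisation of the benzylic esters by selenous acid competes, and the sequence may stall at mixtures of alcohol and enal. The fallback sets out from 23 and ends at target 25. Ene-type allylic chlorination with hypochlorous acid made in situ (Ca(OCl)2, solid CO2, CH2Cl2/H2O, 0 °C), which is specific for electron-rich alkenes, would give the allylic chloride F9. Kornblum-type oxidation of the chloride with N-methylmorpholine N-oxide (NaI cat., MeCN, rt) would give 25 without a selenium reagent.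

Step 8. The oxoammonium salt may over-oxidise or cleave the vicinal diol, or the free hydroxy aldehyde may be lost by dimerisation and hemiacetal ester formation while the oxidation is still running. The fallback sets out from diol 14 and rejoins at 15. Bis-silylation (Et3SiCl, imidazole, CH2Cl2) would give the bis(triethylsilyl) ether F10. Swern oxidation (oxalyl chloride, DMSO, then Et3N, −78 → −30 °C), which converts a primary triethylsilyl ether directly into the aldehyde and leaves the secondary one in place, would give the 2-(triethylsilyloxy) aldehyde F11. Brief treatment with AcOH/THF/H2O at 0 °C would release 15 just before use.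

Further compounds
F1 | step 9 | 1-(4-bromo-3-iodophenyl)ethan-1-one (purchased) | CC(=O)c1ccc(Br)c(I)c1
F2 | step 9 | (1R)-1-(4-bromo-3-iodophenyl)ethan-1-ol | C[C@@H](O)c1ccc(Br)c(I)c1
F3 | step 9 | [(1R)-1-(4-bromo-3-iodophenyl)ethoxy](tert-butyl)dimethylsilane | C[C@@H](O[Si](C)(C)C(C)(C)C)c1ccc(Br)c(I)c1
F4 | step 9 | (2R)-3-(benzyloxy)-2-(tert-butyldimethylsilyloxy)-3-methylbutanal | O=C[C@H](O[Si](C)(C)C(C)(C)C)C(C)(C)OCc1ccccc1
F5 | step 9 | {2-bromo-5-[(1R)-1-(tert-butyldimethylsilyloxy)ethyl]phenyl}magnesium chloride (LiCl complex, formed in the flask) | C[C@@H](O[Si](C)(C)C(C)(C)C)c1ccc(Br)c([Mg]Cl)c1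
F6 | step 9 | (1S,2S)-3-(benzyloxy)-1-{2-bromo-5-[(1R)-1-(tert-butyldimethylsilyloxy)ethyl]phenyl}-2-(tert-butyldimethylsilyloxy)-3-methylbutan-1-ol | CC(C)(OCc1ccccc1)[C@@H](O[Si](C)(C)C(C)(C)C)[C@@H](O)c1cc(ccc1Br)[C@@H](C)O[Si](C)(C)C(C)(C)C
F7 | step 9 | (1S,2S)-3-(benzyloxy)-1-{2-bromo-5-[(1R)-1-hydroxyethyl]phenyl}-3-methylbutane-1,2-diol | CC(C)(OCc1ccccc1)[C@@H](O)[C@@H](O)c1cc(ccc1Br)[C@@H](C)O
F8 | step 9 | (2S,3S)-2-[2-(benzyloxy)propan-2-yl]-5-[(1R)-1-hydroxyethyl]-2,3-dihydro-1-benzofuran-3-ol | CC(C)(OCc1ccccc1)[C@H]1Oc2ccc([C@@H](C)O)cc2[C@@H]1O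
F9 | step 14 | (1R)-1-[(2R,3S)-2-(3-chloroprop-1-en-2-yl)-3-{[(2E)-2-methylbut-2-enoyl]oxy}-2,3-dihydro-1-benzofuran-5-yl]ethyl (2E)-2-methylbut-2-enoate | C=C(CCl)[C@H]1Oc2ccc([C@@H](C)OC(=O)/C(C)=C/C)cc2[C@@H]1OC(=O)/C(C)=C/C
F10 | step 8 | (2S)-3-(benzyloxy)-3-methyl-1,2-bis(triethylsilyloxy)butane | CC[Si](CC)(CC)OC[C@H](O[Si](CC)(CC)CC)C(C)(C)OCc1ccccc1
F11 | step 8 | (2R)-3-(benzyloxy)-3-methyl-2-(triethylsilyloxy)butanal | O=C[C@H](O[Si](CC)(CC)CC)C(C)(C)OCc1ccccc1
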